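## The problem

1. Target 18 is (3R)-3-hydroxy-7,8-didehydro-8′-apo-β-caroten-8′-al. In carotenoid numbering the cyclohexene ring is C1 (gem-dimethyl), C2, C3 (carbinol), C4, C5 (methyl) and C6. The chain runs from the alkyne C7≡C8 through the all-E heptaene C9=C10 … C10′=C9′ (methyls on C9, C13, C13′, C9′) to the formyl carbon C8′.
2. The single stereocentre C3 lies between two methylene groups. Nothing nearby can direct a reagent to it and it directs nothing itself, so an external chiral agent must set it on a small ring precursor.
3. The most hindered bond is C6–C7, because C6 is a fully substituted sp2 carbon between quaternary C1 and methyl-bearing C5.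
4. Six of the seven double bonds prefer E on thermodynamic grounds, but C9=C10 does not. C9 carries a methyl group and a slim, linear alkynyl group, so placing the alkyne cis to C11 costs nothing, and iodine, heat or light equilibration cannot repair this bond once the alkyne is present.
5. The two chain ends differ (ring-alkyne against formyl). A linear build-up would therefore need repeated end differentiation while carrying a polyenal that is sensitive to acid, light, oxygen and hard nucleophiles.
6. The feature that makes the key step possible is hidden symmetry. The twenty carbons C8 to C8′, methyls included, are related in pairs by an inversion centre at the midpoint of C15=C15′, and C8 and C8′ are both at the aldehyde oxidation level. An inner alkyne carbon is what a formyl carbon becomes when a diazomethyl anion adds one carbon (C7), so the chain is dialdehyde 16 in disguise.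
7. In 16 the substituent on C9 is a formyl group, so 9E is thermodynamically favoured there and can be fixed before the alkyne exists.
8. C1 is quaternary, so a C6 ketone can enolise only towards C5 and gives a single enol triflate.

## Retrosynthesis

**C6–C7 (18 ⇒ 7 + 17).** The last bond made is the hindered sp2–sp bond.
- Cutting C8–C9 instead would leave C8 on the ring side and destroy the chain symmetry. Cutting any C=C would put the chiral ring into a long linear sequence.
- This cut puts C3 into the nine-carbon hydroxy enol triflate 7 and all seven E double bonds into the achiral C21 ynal 17.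
- The forward reaction must tolerate a free hydroxyl, a formyl group and a heptaene, and must leave every double bond alone. A palladium/copper alkynylation of an enol triflate does this, and a rod-like sp nucleophile is the smallest possible partner for crowded C6.

**C7 (17 ⇒ 16), the key simplification.** Removing C7 and restoring oxygen on C8 turns the unsymmetrical 17 into the C2h-symmetric dialdehyde 16.
- 16 has only ten different carbons, all its double bonds prefer E, and it crystallises.
- The neighbouring option, a two-carbon unit C7–C8 joined to C9, has no symmetric precursor.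
- The forward reaction must convert one of two equivalent formyl groups into an ethynyl group without touching C9=C10. Because the groups are equivalent, the only question is how many react.

**C11=C12 and C11′=C12′ together (16 ⇒ 14 ⇒ 13 ⇒ 10 + two 9).** Both bonds are cut at once, so one two-directional olefination of the C10 dialdehyde 10 with two molecules of the C5 phosphonate 9 builds the C20 skeleton as diester 13.
- Reduction to diol 14 and allylic oxidation then give 16.
- Cutting at C9=C10 would need two extensions per side.
- The olefination needs only a preference for E, since 13 can be equilibrated to all-E.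

**C–P (9 ⇒ 8).** The phosphonate comes from the allylic bromide 8 by phosphite alkylation. The E geometry of the future C9=C10 is already present in 8.

**C6–O and the silyl group (7 ⇒ 6 ⇒ 4 ⇒ 3).** The triflate oxygen is the carbonyl oxygen of ketone 4.
- C1 is quaternary, so only enolate 5 can form and the regiochemistry of 6 is unambiguous.
- The methyl-bearing stereocentre of 4 is erased, so only the carbinol configuration of 3 matters.
- The silyl ether is needed only for the strong base. It is removed at the stage of 6, which leaves no deprotection after the union.

**Two C–H bonds (3 ⇒ 2 ⇒ 1).** Hydroxy ketone 3 comes from achiral ketoisophorone 1 by enzymatic C=C reduction to 2 and enzymatic reduction of the unhindered carbonyl. The carbinol flanked by two methylenes is the kind of centre an active site distinguishes and a small hydride reagent does not.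

## Roads not taken

**Alternative 1:** the most obvious route grows the chain outward from the ring by cutting C11=C12 and then C11′=C12′.
- Forward key step: Wittig reaction of the acetylenic C15 phosphonium salt A1 with one formyl group of 10 to give the C25 aldehyde A2. A C5 extension with 9 and a redox adjustment follow.
- The ylide of A1 is delocalised over C11–C10–C9, which lowers the C9=C10 bond order. Geometry therefore leaks at the one double bond that equilibration cannot repair.
- The chiral, hydroxylated ring is carried through the whole linear sequence, and A1 still needs the C6–C7 bond to be made.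
- The chosen plan fixes 9E while C8 is a carbonyl carbon and attaches the ring in the last step.

**Alternative 2:** cut C8–C9.
- Forward key step: Sonogashira coupling of the ring alkyne A3 with the polyenyl iodide A4. This is stereospecific at C9.
- A4 has iodine at one end and formyl at the other, so it has no symmetric precursor and must be built stepwise from end-differentiated pieces. A terminal iodoheptaene is also more fragile than 16 or 17.
- A3 itself comes from triflate 7 by coupling with a silylacetylene and desilylation. The hindered coupling is therefore not avoided and two steps are added.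

**Alternative 3:** cut inside the triple bond C7≡C8.
- Forward key step: addition of the carbanion of sulfone A5 to one formyl group of 16, derivatisation of the alkoxide, and double elimination to the alkyne.
- This also uses 16 and has C6–C7 preformed.
- The two eliminations need an excess of strong base in the presence of the second formyl group.
- After the first elimination, the allylic hydrogens on C4 and on the C5 methyl group are vinylogous to the sulfone. They are more acidic than the vinylic H8 that must leave, so sulfinate loss towards the ring competes.
- A5 would be made from 6 by carbonylation, reduction and sulfinate displacement, which is several steps more than 7.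

Key step: step 9

Assumption: compounds 8 and 10 are taken as catalogue chemicals, 10 being the standard C10 building block of carotenoid manufacture.

## Steps

Step 1
Reactants: 1 ketoisophorone (2,6,6-trimethylcyclohex-2-ene-1,4-dione)
Product: 3 (4R,6R)-4-hydroxy-2,2,6-trimethylcyclohexanone (actinol), via (6R)-levodione 2 (not isolated)
Conditions: ene-reductase (Old Yellow Enzyme family), then (6R)-levodione reductase (short-chain dehydrogenase/ketoreductase class), cat. NAD+/NADP+, glucose dehydrogenase, D-glucose, phosphate buffer pH 7, 30 °C, one pot
Reagents that add atoms: none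
Why: Known two-enzyme reduction of this enedione: the ene-reductase transfers hydride from reduced flavin to C3 and a proton to C2 on the opposite face to give (6R)-2, and the ketoreductase then delivers nicotinamide hydride to one face of the unhindered C4 carbonyl only, which sets the (4R)-carbinol, the future C3 of 18. The C1 carbonyl is shielded by the gem-dimethyl group and stays. The C6 centre is of no consequence, since step 3 erases it.

Step 2
Reactants: 3 (4R,6R)-4-hydroxy-2,2,6-trimethylcyclohexanone
Product: 4 (4R,6R)-4-(tert-butyldimethylsilyloxy)-2,2,6-trimethylcyclohexanone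
Conditions: TBSCl, imidazole, DMF, 25 °C
Reagents that add atoms: tert-butyldimethylsilyl chloride, CC(C)(C)[Si](C)(C)Cl
Why: Standard silylation of a secondary alcohol with a silyl chloride and imidazole; the ketone and both stereocentres are untouched, and the ether masks the hydroxyl proton against the strong base of step 3.

Step 3
Reactants: 4 (4R,6R)-4-(tert-butyldimethylsilyloxy)-2,2,6-trimethylcyclohexanone
Product: 6 (4R)-4-(tert-butyldimethylsilyloxy)-2,6,6-trimethylcyclohex-1-en-1-yl trifluoromethanesulfonate, via lithium enolate 5 (not isolated)
Conditions: LiN(i-Pr)2 (1.2 equiv), THF, –78 → 0 °C; PhNTf2 (1.2 equiv), 0 → 25 °C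
Reagents that add atoms: N-phenylbis(trifluoromethanesulfonimide), O=S(=O)(N(c1ccccc1)S(=O)(=O)C(F)(F)F)C(F)(F)F
Why: C2 is quaternary, so only C6–H can be removed and a single tetrasubstituted enolate 5 forms and is O-sulfonylated (enol triflate synthesis, known for 2,2,6-trimethylcyclohexanones). The C6 stereocentre disappears, the silyloxy group sits γ to the carbonyl and cannot leave by E1cB elimination, and C4 keeps its configuration.

Step 4
Reactants: 6 (4R)-4-(tert-butyldimethylsilyloxy)-2,6,6-trimethylcyclohex-1-en-1-yl trifluoromethanesulfonate
Product: 7 (4R)-4-hydroxy-2,6,6-trimethylcyclohex-1-en-1-yl trifluoromethanesulfonate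
Conditions: aq. HF (48 %), MeCN, 0 → 25 °C
Reagents that add atoms: none
Why: Acidic fluoride cleavage of a secondary silyl ether; enol triflates are inert to aqueous HF, whereas basic fluoride sources could attack sulfur. Deprotection is placed here so that nothing has to be removed after the polyenal is attached.

Step 5
Reactants: 8 ethyl (E)-4-bromo-2-methylbut-2-enoate
Product: 9 ethyl (E)-4-(diethoxyphosphoryl)-2-methylbut-2-enoate
Conditions: P(OEt)3 (1.1 equiv), neat, 130 °C, volatile by-product distilled off
Reagents that add atoms: triethyl phosphite, CCOP(OCC)OCC
Why: Michaelis–Arbuzov reaction of a primary allylic bromide: SN2 attack of phosphorus at C4 and dealkylation by bromide, with the E-trisubstituted double bond untouched.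

Step 6
Reactants: 9 ethyl (E)-4-(diethoxyphosphoryl)-2-methylbut-2-enoate (2.2 equiv), 10 (2E,4E,6E)-2,7-dimethylocta-2,4,6-trienedial
Product: 13 diethyl (2E,4E,6E,8E,10E,12E,14E)-2,6,11,15-tetramethylhexadeca-2,4,6,8,10,12,14-heptaenedioate (diethyl crocetinate), via sodium phosphonate carbanion 11 (not isolated), via C15 aldehyde ester 12 (not isolated)
Conditions: NaH (2.2 equiv), THF, 0 °C; add 10, 0 → 25 °C; crude product: cat. I2, toluene, daylight, 25 °C, then crystallisation
Reagents that add atoms: none
Why: Two-directional Horner–Wadsworth–Emmons olefination: carbanion 11 attacks through the carbon α to phosphorus, first one and then the other formyl group of 10, and forms C11=C12 and C11′=C12′ mainly E, as stabilised allylic phosphonates do. Every double bond of 13 prefers E (at C9=C10 because the ester stays coplanar with the chain only when trans to it), so iodine-catalysed equilibration and crystallisation should funnel any Z isomers into the all-E diester.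

Step 7
Reactants: 13 diethyl crocetinate
Product: 14 (2E,4E,6E,8E,10E,12E,14E)-2,6,11,15-tetramethylhexadeca-2,4,6,8,10,12,14-heptaene-1,16-diol (crocetindiol)
Conditions: i-Bu2AlH (5 equiv), CH2Cl2, –78 → –20 °C; aq. potassium sodium tartrate
Reagents that add atoms: none
Why: 1,2-Reduction of conjugated esters to allylic alcohols with i-Bu2AlH, standard for carotenoid esters; the polyene is inert to the hydride at low temperature.

Step 8
Reactants: 14 crocetindiol
Product: 16 (2E,4E,6E,8E,10E,12E,14E)-2,6,11,15-tetramethylhexadeca-2,4,6,8,10,12,14-heptaenedial (crocetindial), via hydroxy aldehyde 15 (not isolated)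
Conditions: MnO2 (activated, excess), CH2Cl2, 25 °C, dark
Reagents that add atoms: none
Why: MnO2 oxidises allylic (here polyenylic) alcohols selectively to enals under neutral conditions and does not go on to acids; geometry is retained and all-E 16 can be purified by crystallisation.

Step 9
Reactants: 16 crocetindial (1.5 equiv)
Product: 17 (2E,4E,6E,8E,10E,12E,14E)-2,6,11,15-tetramethylheptadeca-2,4,6,8,10,12,14-heptaen-16-ynal
Conditions: Me3SiCHN2 (1.0 equiv), n-BuLi (1.0 equiv), THF, –78 °C; added slowly to 16 in THF, –78 → 0 °C; H2O; dark
Reagents that add atoms: (trimethylsilyl)diazomethane, C[Si](C)(C)C=[N+]=[N-]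
Why: Lithiated Me3SiCHN2 adds 1,2 to one formyl group of 16, the β-silyl alkoxide loses silanolate in a Peterson-type elimination, the diazoalkene loses N2, and the alkylidene carbene undergoes a 1,2-hydrogen shift to the terminal alkyne C7≡C8 (Colvin homologation, the aprotic relative of the Seyferth–Gilbert reaction, established for α-branched conjugated enals). No ring is closed and no stereocentre is made; what the step transfers is geometry, because C9=C10 takes no part in any bond change and the 9E geometry fixed under thermodynamic control in 13 and 16 passes unchanged into an enyne in which it could no longer be corrected. The two formyl groups are equivalent through the inversion centre at C15=C15′, so no site selectivity is needed and either one gives the same 17; the only selectivity needed is single against double reaction. This is secured first by stoichiometry, the reagent being limiting and added to an excess of 16. It is secured second by the substrate: in 16 each formyl group is activated by the other acceptor through the heptaene, and the first addition turns one acceptor into an alkoxide at –78 °C, so the remaining formyl group is less electrophilic than those of unreacted 16, the same logic that underlies the routine mono-olefination of polyene dialdehydes with one equivalent of an ylide. The aprotic medium avoids the conjugate addition of methanol that troubles the carbonate/methanol variant with enals. Material that has reacted twice or not at all differs from 17 by one formyl group each way, so chromatography should separate it, and unreacted 16 is recycled.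

Step 10
Reactants: 7 (4R)-4-hydroxy-2,6,6-trimethylcyclohex-1-en-1-yl trifluoromethanesulfonate, 17 C21 polyenynal
Product: 18 (2E,4E,6E,8E,10E,12E,14E)-17-[(4R)-4-hydroxy-2,6,6-trimethylcyclohex-1-en-1-yl]-2,6,11,15-tetramethylheptadeca-2,4,6,8,10,12,14-heptaen-16-ynal, the target
Conditions: Pd(PPh3)4 (5 mol %), CuI (10 mol %), Et3N (3 equiv), DMF, degassed, dark, 25 → 45 °C
Reagents that add atoms: none
Why: Sonogashira coupling: zerovalent palladium inserts into the C6–O bond of triflate 7, the copper acetylide formed from 17, CuI and Et3N transmetalates, and reductive elimination forms C6–C7; couplings of 2,6,6-trimethylcyclohexenyl triflates with small enynes are close precedent. The rod-like acetylide is the least demanding nucleophile for a palladium centre held between C1 and C5, and the hydroxyl and formyl groups are spectators. No double bond and not C3 is involved, so 9E, the other E bonds and 3R are carried into 18 unchanged.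

## Compound list

1 | ketoisophorone (2,6,6-trimethylcyclohex-2-ene-1,4-dione) | CC1=CC(=O)CC(C)(C)C1=O | starting material
2 | (6R)-levodione ((6R)-2,2,6-trimethylcyclohexane-1,4-dione) | C[C@H]1C(=O)C(C)(C)CC(=O)C1 | intermediate (not isolated)
3 | (4R,6R)-4-hydroxy-2,2,6-trimethylcyclohexanone (actinol) | C[C@H]1C(=O)C(C)(C)C[C@H](O)C1 | intermediate
4 | (4R,6R)-4-(tert-butyldimethylsilyloxy)-2,2,6-trimethylcyclohexanone | C[C@H]1C(=O)C(C)(C)C[C@H](O[Si](C)(C)C(C)(C)C)C1 | intermediate
5 | lithium (4R)-4-(tert-butyldimethylsilyloxy)-2,6,6-trimethylcyclohex-1-en-1-olate | CC1=C([O-])C(C)(C)C[C@H](O[Si](C)(C)C(C)(C)C)C1.[Li+] | intermediate (not isolated)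
6 | (4R)-4-(tert-butyldimethylsilyloxy)-2,6,6-trimethylcyclohex-1-en-1-yl trifluoromethanesulfonate | CC1=C(OS(=O)(=O)C(F)(F)F)C(C)(C)C[C@H](O[Si](C)(C)C(C)(C)C)C1 | intermediate
7 | (4R)-4-hydroxy-2,6,6-trimethylcyclohex-1-en-1-yl trifluoromethanesulfonate | CC1=C(OS(=O)(=O)C(F)(F)F)C(C)(C)C[C@H](O)C1 | intermediate
8 | ethyl (E)-4-bromo-2-methylbut-2-enoate | CCOC(=O)/C(C)=C/CBr | starting material
9 | ethyl (E)-4-(diethoxyphosphoryl)-2-methylbut-2-enoate | CCOC(=O)/C(C)=C/CP(=O)(OCC)OCC | intermediate
10 | (2E,4E,6E)-2,7-dimethylocta-2,4,6-trienedial | O=C/C(C)=C/C=C/C=C(\C)C=O | starting material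
11 | sodium salt of the carbanion of 9 | CCOC(=O)/C(C)=C/[CH-]P(=O)(OCC)OCC.[Na+] | intermediate (not isolated)
12 | ethyl (2E,4E,6E,8E,10E)-2,6,11-trimethyl-12-oxododeca-2,4,6,8,10-pentaenoate | CCOC(=O)/C(C)=C/C=C/C(C)=C/C=C/C=C(\C)C=O | intermediate (not isolated)
13 | diethyl (all-E)-2,6,11,15-tetramethylhexadeca-2,4,6,8,10,12,14-heptaenedioate (diethyl crocetinate) | CCOC(=O)/C(C)=C/C=C/C(C)=C/C=C/C=C(C)/C=C/C=C(\C)C(=O)OCC | intermediate
14 | (all-E)-2,6,11,15-tetramethylhexadeca-2,4,6,8,10,12,14-heptaene-1,16-diol (crocetindiol) | OC/C(C)=C/C=C/C(C)=C/C=C/C=C(C)/C=C/C=C(\C)CO | intermediate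
15 | (all-E)-16-hydroxy-2,6,11,15-tetramethylhexadeca-2,4,6,8,10,12,14-heptaenal | OC/C(C)=C/C=C/C(C)=C/C=C/C=C(C)/C=C/C=C(\C)C=O | intermediate (not isolated)
16 | (all-E)-2,6,11,15-tetramethylhexadeca-2,4,6,8,10,12,14-heptaenedial (crocetindial) | O=C/C(C)=C/C=C/C(C)=C/C=C/C=C(C)/C=C/C=C(\C)C=O | intermediate
17 | (all-E)-2,6,11,15-tetramethylheptadeca-2,4,6,8,10,12,14-heptaen-16-ynal | C#C/C(C)=C/C=C/C(C)=C/C=C/C=C(C)/C=C/C=C(\C)C=O | intermediate
18 | (3R)-3-hydroxy-7,8-didehydro-8′-apo-β-caroten-8′-al | CC1=C(C#C/C(C)=C/C=C/C(C)=C/C=C/C=C(C)/C=C/C=C(\C)C=O)C(C)(C)C[C@H](O)C1 | target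

## Step count and least certain steps

Total: 10 steps. The longest linear sequence is 6 steps (steps 5 to 10, from 8 to 18). The ring branch has 5 steps (steps 1 to 4 and step 10).

**Step 9 (key step).**
- Risk: homologation at both ends is the most likely failure. The electronic link between the two formyl groups through fourteen conjugated carbons is weak, and the once-reacted material is more soluble than 16 at low temperature, so it meets the reagent more readily. Poor solubility of 16 may also hold conversion down.
- Fallback: the ends are told apart at the redox stage instead of in the C–C bond formation. It sets out from diol 14, whose oxidation with a limited amount of MnO2 is stopped at hydroxy aldehyde 15, which is now isolated. Diol, hydroxy aldehyde and dialdehyde differ strongly in polarity, and the first formyl group slows oxidation of the far carbinol. Compound 15 has a single electrophilic end and can be treated with an excess of lithiated Me3SiCHN2 to give the polyenynol (all-E)-2,6,11,15-tetramethylheptadeca-2,4,6,8,10,12,14-heptaen-16-yn-1-ol F1. MnO2 oxidation of F1 comes back to the route at 17.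

**Step 10.**
- Risk: reaction at crowded C6 may be slow. That leaves time for oxidative dimerisation of the terminal alkyne at copper and for geometrical isomerisation of the polyene on prolonged warming.
- Fallback: C6–C7 is made by carbonyl addition instead of cross-coupling. It sets out from 17 and ketone 4. Compound 17 is masked with HC(OMe)3 and cat. pyridinium p-toluenesulfonate in MeOH as the dimethyl acetal F2. Deprotonation of F2 with n-BuLi at –78 °C and addition to 4 gives the tertiary propargylic alcohol F3, as a mixture of epimers at the new carbinol carbon. Dehydration with POCl3/pyridine removes the C5 hydrogen and gives the silyl ether acetal of the target F4, both epimers converging. Aqueous HF in MeCN cleaves the silyl ether and the acetal and comes back to the route at 18.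

**Step 6.**
- Risk: the geometry of the future C9=C10 may be lost through the delocalised carbanion 11. The second olefination may also stay incomplete once the sparingly soluble intermediate separates.
- Fallback: the polarity of the olefination is reversed, so that C9=C10 sits in the aldehyde partner and never in an allyl anion. It sets out from 10. NaBH4 reduces 10 to (2E,4E,6E)-2,7-dimethylocta-2,4,6-triene-1,8-diol F5, and PPh3·HBr in MeOH converts F5 into the bis(triphenylphosphonium) dibromide F6. A double Wittig reaction of F6 (NaOMe, CH2Cl2/MeOH) with two equivalents of bought ethyl (E)-2-methyl-4-oxobut-2-enoate F7, followed by the same iodine equilibration, comes back to the route at 13.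

**Step 1.**
- Risk: the ketoreductase may reduce the C4 carbonyl of 1 before the C=C bond has been reduced. The face selectivity at C4 may also be incomplete with a given enzyme preparation.
- Fallback: the carbinol is set by a metal catalyst on the enedione, where the two flanks of C4 differ (vinyl against methylene). It sets out from 1. Asymmetric transfer hydrogenation with RuCl(p-cymene)(TsDPEN), using the enantiomer that delivers the 4S alcohol, in i-PrOH gives (4S)-4-hydroxy-2,6,6-trimethylcyclohex-2-en-1-one F8. TBSCl/imidazole then gives its silyl ether F9. Conjugate reduction of F9 with LiBH(s-Bu)3 in THF at –78 °C adds hydride to C3 and forms enolate 5 directly, and trapping with PhNTf2 comes back to the route at 6.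

## Further compounds

F1 | step 9 | (all-E)-2,6,11,15-tetramethylheptadeca-2,4,6,8,10,12,14-heptaen-16-yn-1-ol | C#C/C(C)=C/C=C/C(C)=C/C=C/C=C(C)/C=C/C=C(\C)CO
F2 | step 10 | dimethyl acetal of 17, (all-E)-17,17-dimethoxy-3,7,12,16-tetramethylheptadeca-3,5,7,9,11,13,15-heptaen-1-yne | C#C/C(C)=C/C=C/C(C)=C/C=C/C=C(C)/C=C/C=C(\C)C(OC)OC
F3 | step 10 | tertiary propargylic alcohol from lithiated F2 and 4 (epimers at the new carbinol carbon, other ring centres as in 4) | C[C@H]1C(O)(C#C/C(C)=C/C=C/C(C)=C/C=C/C=C(C)/C=C/C=C(\C)C(OC)OC)C(C)(C)C[C@H](O[Si](C)(C)C(C)(C)C)C1
F4 | step 10 | tert-butyldimethylsilyl ether dimethyl acetal of 18 | CC1=C(C#C/C(C)=C/C=C/C(C)=C/C=C/C=C(C)/C=C/C=C(\C)C(OC)OC)C(C)(C)C[C@H](O[Si](C)(C)C(C)(C)C)C1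
F5 | step 6 | (2E,4E,6E)-2,7-dimethylocta-2,4,6-triene-1,8-diol | OC/C(C)=C/C=C/C=C(\C)CO
F6 | step 6 | [(2E,4E,6E)-2,7-dimethylocta-2,4,6-triene-1,8-diyl]bis(triphenylphosphonium) dibromide | [Br-].[Br-].c1ccccc1[P+](c1ccccc1)(c1ccccc1)C/C(C)=C/C=C/C=C(\C)C[P+](c1ccccc1)(c1ccccc1)c1ccccc1
F7 | step 6 | ethyl (E)-2-methyl-4-oxobut-2-enoate | CCOC(=O)/C(C)=C/C=O
F8 | step 1 | (4S)-4-hydroxy-2,6,6-trimethylcyclohex-2-en-1-one | CC1=C[C@@H](O)CC(C)(C)C1=O
F9 | step 1 | (4S)-4-(tert-butyldimethylsilyloxy)-2,6,6-trimethylcyclohex-2-en-1-one | CC1=C[C@@H](O[Si](C)(C)C(C)(C)C)CC(C)(C)C1=O
A1 | alternative 1 | [(2E)-5-[(4R)-4-hydroxy-2,6,6-trimethylcyclohex-1-en-1-yl]-3-methylpent-2-en-4-yn-1-yl]triphenylphosphonium bromide | CC1=C(C#C/C(C)=C/C[P+](c2ccccc2)(c2ccccc2)c2ccccc2)C(C)(C)C[C@H](O)C1.[Br-]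
A2 | alternative 1 | (3R)-3-hydroxy-7,8-didehydro-12′-apo-β-caroten-12′-al | CC1=C(C#C/C(C)=C/C=C/C(C)=C/C=C/C=C(\C)C=O)C(C)(C)C[C@H](O)C1
A3 | alternative 2 | (1R)-4-ethynyl-3,5,5-trimethylcyclohex-3-en-1-ol | CC1=C(C#C)C(C)(C)C[C@H](O)C1
A4 | alternative 2 | (2E,4E,6E,8E,10E,12E,14E)-15-iodo-2,6,11-trimethylhexadeca-2,4,6,8,10,12,14-heptaenal | I/C(C)=C/C=C/C(C)=C/C=C/C=C(C)/C=C/C=C(\C)C=O
A5 | alternative 3 | (1R)-3,5,5-trimethyl-4-[(phenylsulfonyl)methyl]cyclohex-3-en-1-ol | CC1=C(CS(=O)(=O)c2ccccc2)C(C)(C)C[C@H](O)C1
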